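**Retrosynthetic overview**

1. The target is read as epigallocatechin-(4β→6)-epigallocatechin 3'-O-gallate; it is reached by hydrogenolysis of its tetradeca-O-benzyl ether.
2. Key disconnection: ring C of the lower unit is opened at C4–C4a and at O1–C2. This leaves a phenol (the upper unit carrying a 2,6-bis(benzyloxy)-4-hydroxyphenyl group on C4) and a three-carbon unit; both bonds are made in one flask by epoxide arylation followed by ortho-ester (acyloxonium) ring closure.
3. Feature that allows this: O1 and C4a sit on neighbouring carbons (C8a, C4a) of the phloroglucinol ring A of the lower unit, so that ring is an ortho C,O-dinucleophile. C2–C3–C4 is a benzylic C–O / secondary C–O(gallate) / CH2 chain, so the C3 gallate can bridge the oxygens on C2 and C3 as a 1,3-dioxolan-2-ylium ion and serve as the leaving group at C2. The only free OH of the phenol lies para to the interflavan bond, which fixes the 4→6 connectivity.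
4. The three-carbon unit is an erythro aryl(oxiranyl)methanol made from 3,4,5-tris(benzyloxy)benzaldehyde (vinyl Grignard addition, Sharpless kinetic resolution); the gallate carbon is brought in as an ortho ester made from the same aldehyde.
5. Order of rings: upper rings A, B and C come from (–)-epigallocatechin; lower ring A is attached to upper C4 as an aryl group; lower ring B and the galloyl ring arrive with the three-carbon unit and the ortho ester; lower ring C is closed last.

Key step: step 11

Remark: the SMILES is read as upper unit (2R,3R,4S), 2,3-cis-3,4-trans, and lower unit (2R,3R) bearing the gallate; (–)-epigallocatechin, 3,5-bis(benzyloxy)phenol and 3,4,5-tris(benzyloxy)benzaldehyde are taken as purchasable.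

**Route**

Step 1
Reactants: 1 (–)-epigallocatechin
Product: 2 5,7,3',4',5'-penta-O-benzyl-(–)-epigallocatechin (3-OH free)
Conditions: BnBr (5.5 equiv), K2CO3, DMF, –10 °C to rt, argon
Reagents that add atoms: benzyl bromide, BrCc1ccccc1
Why: Williamson etherification: the five phenols are far more acidic than the secondary 3-OH, so they should be benzylated selectively, and the mild base and low temperature limit C-benzylation and base-induced opening of ring C, so C2 and C3 stay untouched.

Step 2
Reactants: 2 5,7,3',4',5'-penta-O-benzyl-(–)-epigallocatechin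
Product: 3 3,5,7,3',4',5'-hexa-O-benzyl-(–)-epigallocatechin
Conditions: NaH, BnBr, DMF, 0 °C to rt
Reagents that add atoms: benzyl bromide, BrCc1ccccc1
Why: Williamson etherification of the secondary alkoxide should cap the 3-OH as a benzyl ether that leaves with all the others in the last step; no stereocenter is involved.

Step 3
Reactants: 3 3,5,7,3',4',5'-hexa-O-benzyl-(–)-epigallocatechin
Product: 4 4β-(2-ethoxyethoxy)-3,5,7,3',4',5'-hexa-O-benzyl-epigallocatechin (2,3-cis, 3,4-trans)
Conditions: DDQ (2 equiv), 2-ethoxyethanol, CH2Cl2, rt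
Reagents that add atoms: 2-ethoxyethanol, CCOCCO
Why: Benzylic oxidation with DDQ: hydride abstraction at C4 (ortho/para to the ring-A ether oxygens) gives a quinone-methide-type cation that the alcohol should trap anti to the 3-benzyloxy group (4β); this new C4 centre only carries a leaving group and is erased in step 5.

Step 4
Reactants: 5 3,5-bis(benzyloxy)phenol
Product: 6 [3,5-bis(benzyloxy)phenoxy]tri(propan-2-yl)silane
Conditions: chlorotriisopropylsilane, imidazole, DMF, rt
Reagents that add atoms: chlorotriisopropylsilane, CC(C)[Si](Cl)(C(C)C)C(C)C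
Why: Silyl ether formation marks the one oxygen of the phloroglucinol unit that must later be free, and the bulk of the silyl group is meant to steer the next C–C bond formation.

Step 5
Reactants: 4 4β-(2-ethoxyethoxy)-hexa-O-benzyl-epigallocatechin; 6 [3,5-bis(benzyloxy)phenoxy]tri(propan-2-yl)silane
Product: 7 4β-[2,6-bis(benzyloxy)-4-(triisopropylsilyloxy)phenyl]-3,5,7,3',4',5'-hexa-O-benzyl-epigallocatechin (2,3-cis, 3,4-trans)
Conditions: 6 (3 equiv), Me3SiOTf (0.5 equiv), CH2Cl2, –78 °C
Reagents that add atoms: none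
Why: Lewis-acid-mediated Friedel–Crafts arylation at C4 of a 4-alkoxyflavan: the arene should add to the benzylic cation anti to the 3-benzyloxy and 2-aryl groups (4β, 3,4-trans, as in the target), and the bulky silyloxy group should shield its two ortho carbons so that the bond forms para to it, between the two benzyloxy groups.

Step 6
Reactants: 7 4β-[2,6-bis(benzyloxy)-4-(triisopropylsilyloxy)phenyl]-hexa-O-benzyl-epigallocatechin
Product: 8 4β-[2,6-bis(benzyloxy)-4-hydroxyphenyl]-3,5,7,3',4',5'-hexa-O-benzyl-epigallocatechin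
Conditions: Bu4NF, THF, 0 °C
Reagents that add atoms: none
Why: Fluoride-induced cleavage of the aryl silyl ether should free only the phenol para to the interflavan bond; benzyl ethers and all stereocenters are untouched.

Step 7
Reactants: 9 3,4,5-tris(benzyloxy)benzaldehyde
Product: 10 rac-1-[3,4,5-tris(benzyloxy)phenyl]prop-2-en-1-ol
Conditions: vinylmagnesium bromide, THF, –78 to 0 °C
Reagents that add atoms: vinylmagnesium bromide, C=C[Mg]Br
Why: Grignard addition to the aldehyde should give the racemic secondary allylic alcohol needed for the resolution.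

Step 8
Reactants: 10 rac-1-[3,4,5-tris(benzyloxy)phenyl]prop-2-en-1-ol
Product: 11 (S)-[(2R)-oxiran-2-yl][3,4,5-tris(benzyloxy)phenyl]methanol (erythro)
Conditions: Ti(OiPr)4 (0.1 equiv), L-(+)-diisopropyl tartrate (0.15 equiv), t-BuOOH (0.6 equiv), 4 Å MS, CH2Cl2, –20 °C
Reagents that add atoms: tert-butyl hydroperoxide, CC(C)(C)OO
Why: Sharpless kinetic resolution (asymmetric epoxidation of a secondary allylic alcohol): with L-(+)-tartrate the (R)-enantiomer of 10 should be epoxidised much faster than the (S)-enantiomer and with high erythro (anti) selectivity, so both stereocenters of 11 are set by the tartrate catalyst, and unreacted (S)-10 is removed by chromatography.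

Step 9
Reactants: 9 3,4,5-tris(benzyloxy)benzaldehyde
Product: 14 3,4,5-tris(benzyloxy)benzonitrile, via aldoxime 12 (not isolated), via O-acetyl aldoxime 13 (not isolated)
Conditions: NH2OH·HCl, pyridine, 60 °C; then Ac2O, 110 °C, same flask
Reagents that add atoms: hydroxylamine hydrochloride, NO.Cl
Why: Oxime formation followed by dehydration with acetic anhydride (aldehyde-to-nitrile conversion) should run in one flask, and the benzyl ethers are inert to it.

Step 10
Reactants: 14 3,4,5-tris(benzyloxy)benzonitrile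
Product: 16 1,2,3-tris(benzyloxy)-5-(trimethoxymethyl)benzene (trimethyl ortho-gallate, tri-O-benzyl), via imidate hydrochloride 15 (not isolated)
Conditions: HCl (g), MeOH (1.2 equiv), CH2Cl2/Et2O, 0 °C; then MeOH (excess), hexane, rt, 3 d
Reagents that add atoms: methanol, CO
Why: Pinner reaction: the nitrile should give the methyl imidate hydrochloride, whose alcoholysis with excess methanol should give the trimethyl ortho ester and NH4Cl; anhydrous HCl at 0 °C does not cleave aryl benzyl ethers.

Step 11
Reactants: 8 4β-[2,6-bis(benzyloxy)-4-hydroxyphenyl]-hexa-O-benzyl-epigallocatechin; 11 (S)-[(2R)-oxiran-2-yl][3,4,5-tris(benzyloxy)phenyl]methanol; 16 1,2,3-tris(benzyloxy)-5-(trimethoxymethyl)benzene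
Product: 20 tetradeca-O-benzyl epigallocatechin-(4β→6)-epigallocatechin 3'-O-gallate, via erythro-diol 17 (not isolated), via cyclic orthoester 18 (not isolated), via dioxolanylium ion 19 (not isolated)
Conditions: 8 (1 equiv), 11 (1.3 equiv), pyridinium p-toluenesulfonate (0.2 equiv), (CF3)2CHOH/CH2Cl2 (1:2), 0 °C to rt; then 16 (2 equiv), 35 °C, same flask
Reagents that add atoms: none
Why: Proposed new method: in the hydrogen-bond-donating fluoroalcohol the ring carbon ortho to the free OH of 8 should open the epoxide of 11 at its terminal CH2 (Friedel–Crafts epoxide arylation; the internal epoxide carbon is inductively deactivated by the neighbouring carbinol) to give erythro-diol 17, whose two hydroxyls are then tied by 16 into cyclic orthoester 18; this ionises to the cis-4,5-disubstituted 2-aryl-1,3-dioxolan-2-ylium ion 19, and the phenol oxygen opens 19 at the benzylic carbon with inversion, which leaves the former ortho-ester carbon as the C3 gallate. The closest known reactions are the fluoroalcohol-promoted arylation of epoxides by electron-rich arenes and the ortho-formate cyclisation of 1-aryl-3-(2-hydroxyaryl)propane-1,2-diols to flavan-3-ol formates; new are their union in one flask, the use of an ortho-gallate so that the activating group is the very ester the target needs, and the erythro (cis-dioxolanylium) series. Ring C of the lower unit is closed by a 6-exo-tet O-alkylation after the intermolecular C–C bond formation. No stereocenter is made from nothing: C3 keeps the oxirane configuration of 11 and C2 is inverted once, so the erythro pair set by the Sharpless resolution is translated stereospecifically into the 2,3-cis (2R,3R) pair. The step needs C- over O-alkylation and 4→6 over 4→8 connectivity, which the phloroglucinol-type ring and the single free hydroxyl of 8 secure (it lies para to the flavanyl group, between two CH positions that are equivalent by rotation about the interflavan bond). It also needs SN2 rather than SN1 at C2, which the 3,4,5-trioxygenated aryl group (one twisted para donor, two inductively withdrawing meta oxygens) and the acyloxy-bearing neighbour carbon favour.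

Step 12
Reactants: 20 tetradeca-O-benzyl epigallocatechin-(4β→6)-epigallocatechin 3'-O-gallate
Product: 21 epigallocatechin-(4β→6)-epigallocatechin 3'-O-gallate (CNP0204196.2)
Conditions: H2 (1 atm), Pd(OH)2/C, THF/MeOH/H2O, rt; filtration and freeze-drying under argon
Reagents that add atoms: none
Why: Hydrogenolysis of the fourteen benzyl ethers under neutral conditions should leave the gallate ester, the two C2–O1 ether bonds and the interflavan C–C bond intact, and touches no stereocenter.

**Compound list**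

1 | (–)-epigallocatechin, (2R,3R)-2-(3,4,5-trihydroxyphenyl)chromane-3,5,7-triol | O[C@@H]1Cc2c(O)cc(O)cc2O[C@@H]1c1cc(O)c(O)c(O)c1 | starting material
2 | 5,7,3',4',5'-penta-O-benzyl-(–)-epigallocatechin | O[C@@H]1Cc2c(OCc3ccccc3)cc(OCc3ccccc3)cc2O[C@@H]1c1cc(OCc2ccccc2)c(OCc2ccccc2)c(OCc2ccccc2)c1 | intermediate
3 | 3,5,7,3',4',5'-hexa-O-benzyl-(–)-epigallocatechin | O(Cc1ccccc1)[C@@H]1Cc2c(OCc3ccccc3)cc(OCc3ccccc3)cc2O[C@@H]1c1cc(OCc2ccccc2)c(OCc2ccccc2)c(OCc2ccccc2)c1 | intermediate
4 | 4β-(2-ethoxyethoxy)-hexa-O-benzyl-epigallocatechin (2,3-cis, 3,4-trans) | CCOCCO[C@H]1c2c(OCc3ccccc3)cc(OCc3ccccc3)cc2O[C@H](c2cc(OCc3ccccc3)c(OCc3ccccc3)c(OCc3ccccc3)c2)[C@@H]1OCc1ccccc1 | intermediate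
5 | 3,5-bis(benzyloxy)phenol | Oc1cc(OCc2ccccc2)cc(OCc2ccccc2)c1 | starting material
6 | [3,5-bis(benzyloxy)phenoxy]tri(propan-2-yl)silane | CC(C)[Si](Oc1cc(OCc2ccccc2)cc(OCc2ccccc2)c1)(C(C)C)C(C)C | intermediate
7 | 4β-[2,6-bis(benzyloxy)-4-(triisopropylsilyloxy)phenyl]-hexa-O-benzyl-epigallocatechin (2,3-cis, 3,4-trans) | CC(C)[Si](Oc1cc(OCc2ccccc2)c([C@H]2c3c(OCc4ccccc4)cc(OCc4ccccc4)cc3O[C@H](c3cc(OCc4ccccc4)c(OCc4ccccc4)c(OCc4ccccc4)c3)[C@@H]2OCc2ccccc2)c(OCc2ccccc2)c1)(C(C)C)C(C)C | intermediate
8 | 4β-[2,6-bis(benzyloxy)-4-hydroxyphenyl]-hexa-O-benzyl-epigallocatechin (2,3-cis, 3,4-trans) | Oc1cc(OCc2ccccc2)c([C@H]2c3c(OCc4ccccc4)cc(OCc4ccccc4)cc3O[C@H](c3cc(OCc4ccccc4)c(OCc4ccccc4)c(OCc4ccccc4)c3)[C@@H]2OCc2ccccc2)c(OCc2ccccc2)c1 | intermediate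
9 | 3,4,5-tris(benzyloxy)benzaldehyde | O=Cc1cc(OCc2ccccc2)c(OCc2ccccc2)c(OCc2ccccc2)c1 | starting material
10 | rac-1-[3,4,5-tris(benzyloxy)phenyl]prop-2-en-1-ol | C=CC(O)c1cc(OCc2ccccc2)c(OCc2ccccc2)c(OCc2ccccc2)c1 | intermediate
11 | (S)-[(2R)-oxiran-2-yl][3,4,5-tris(benzyloxy)phenyl]methanol (erythro) | O[C@H]([C@H]1CO1)c1cc(OCc2ccccc2)c(OCc2ccccc2)c(OCc2ccccc2)c1 | intermediate
12 | (E)-3,4,5-tris(benzyloxy)benzaldehyde oxime (not isolated) | O/N=C/c1cc(OCc2ccccc2)c(OCc2ccccc2)c(OCc2ccccc2)c1 | intermediate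
13 | (E)-3,4,5-tris(benzyloxy)benzaldehyde O-acetyloxime (not isolated) | CC(=O)O/N=C/c1cc(OCc2ccccc2)c(OCc2ccccc2)c(OCc2ccccc2)c1 | intermediate
14 | 3,4,5-tris(benzyloxy)benzonitrile | N#Cc1cc(OCc2ccccc2)c(OCc2ccccc2)c(OCc2ccccc2)c1 | intermediate
15 | methyl 3,4,5-tris(benzyloxy)benzimidate hydrochloride (not isolated) | COC(=[NH2+])c1cc(OCc2ccccc2)c(OCc2ccccc2)c(OCc2ccccc2)c1.[Cl-] | intermediate
16 | 1,2,3-tris(benzyloxy)-5-(trimethoxymethyl)benzene | COC(OC)(OC)c1cc(OCc2ccccc2)c(OCc2ccccc2)c(OCc2ccccc2)c1 | intermediate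
17 | (1S,2R)-1-[3,4,5-tris(benzyloxy)phenyl]-3-aryl-propane-1,2-diol, aryl = ring D of 8 bonded through the carbon ortho to its free OH (erythro; not isolated) | O[C@H]([C@H](O)Cc1c(O)cc(OCc2ccccc2)c([C@H]2c3c(OCc4ccccc4)cc(OCc4ccccc4)cc3O[C@H](c3cc(OCc4ccccc4)c(OCc4ccccc4)c(OCc4ccccc4)c3)[C@@H]2OCc2ccccc2)c1OCc1ccccc1)c1cc(OCc2ccccc2)c(OCc2ccccc2)c(OCc2ccccc2)c1 | intermediate
18 | cyclic ortho ester of 17: 2-methoxy-2-[3,4,5-tris(benzyloxy)phenyl]-1,3-dioxolane, cis-4,5-disubstituted, both carbinol configurations of 17 kept, mixture at the ortho-ester carbon (not isolated) | COC1(c2cc(OCc3ccccc3)c(OCc3ccccc3)c(OCc3ccccc3)c2)O[C@@H](c2cc(OCc3ccccc3)c(OCc3ccccc3)c(OCc3ccccc3)c2)[C@@H](Cc2c(O)cc(OCc3ccccc3)c([C@H]3c4c(OCc5ccccc5)cc(OCc5ccccc5)cc4O[C@H](c4cc(OCc5ccccc5)c(OCc5ccccc5)c(OCc5ccccc5)c4)[C@@H]3OCc3ccccc3)c2OCc2ccccc2)O1 | intermediate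
19 | 2-[3,4,5-tris(benzyloxy)phenyl]-1,3-dioxolan-2-ylium ion from 18, cis-4,5-disubstituted, tosylate as counter-ion (not isolated) | C1(c2cc(OCc3ccccc3)c(OCc3ccccc3)c(OCc3ccccc3)c2)=[O+][C@@H](c2cc(OCc3ccccc3)c(OCc3ccccc3)c(OCc3ccccc3)c2)[C@@H](Cc2c(O)cc(OCc3ccccc3)c([C@H]3c4c(OCc5ccccc5)cc(OCc5ccccc5)cc4O[C@H](c4cc(OCc5ccccc5)c(OCc5ccccc5)c(OCc5ccccc5)c4)[C@@H]3OCc3ccccc3)c2OCc2ccccc2)O1 | intermediate
20 | tetradeca-O-benzyl epigallocatechin-(4β→6)-epigallocatechin 3'-O-gallate (all phenols and the upper 3-OH as benzyl ethers) | O=C(O[C@@H]1Cc2c(cc(OCc3ccccc3)c([C@H]3c4c(OCc5ccccc5)cc(OCc5ccccc5)cc4O[C@H](c4cc(OCc5ccccc5)c(OCc5ccccc5)c(OCc5ccccc5)c4)[C@@H]3OCc3ccccc3)c2OCc2ccccc2)O[C@@H]1c1cc(OCc2ccccc2)c(OCc2ccccc2)c(OCc2ccccc2)c1)c1cc(OCc2ccccc2)c(OCc2ccccc2)c(OCc2ccccc2)c1 | intermediate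
21 | (2R,3R)-5,7-dihydroxy-2-(3,4,5-trihydroxyphenyl)-6-[(2R,3R,4S)-3,5,7-trihydroxy-2-(3,4,5-trihydroxyphenyl)chroman-4-yl]chroman-3-yl 3,4,5-trihydroxybenzoate | O=C(O[C@@H]1Cc2c(cc(O)c([C@H]3c4c(O)cc(O)cc4O[C@H](c4cc(O)c(O)c(O)c4)[C@@H]3O)c2O)O[C@@H]1c1cc(O)c(O)c(O)c1)c1cc(O)c(O)c(O)c1 | target

**Step count and risks**

Total step count: 12. Longest linear sequence: 7 steps (1, 2, 3, 5, 6, 11, 12).

Steps most likely to fail:

1. Step 11. In the first stage the phenol may be O-alkylated, or the benzylic carbinol of 11 may ionise and alkylate the ring through the wrong carbon, instead of the ring attacking the terminal epoxide carbon. In the second stage reversible heterolysis of the benzylic C–O bond of the dioxolanylium ion would leak configuration at C2 towards the 2,3-trans series, and the acid may also cleave the interflavan bond. Fallback with known chemistry, forming the O–C2 bond first under neutral conditions; it sets out from 8 and 11 and comes back at 20. Mitsunobu etherification of 8 with 11 (PPh3, diisopropyl azodicarboxylate, toluene, 0 °C) should give, with inversion at the carbinol carbon, the aryl 1-aryl-2,3-epoxypropyl ether F1. Epoxide–arene cyclisation of this glycidyl-type aryl ether in (CF3)2CHOH at rt (6-endo attack of the ring carbon ortho to the ether oxygen on the terminal epoxide carbon) should give the 2,3-cis-flavan-3-ol F2. Steglich esterification of F2 with commercial 3,4,5-tris(benzyloxy)benzoic acid (N,N'-dicyclohexylcarbodiimide, 4-(dimethylamino)pyridine, CH2Cl2) should then give 20.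

2. Step 5. The arylation may show poor regioselectivity (bond formation next to the silyl ether instead of para to it), the silyl group may be lost under the Lewis acid, and the cation may self-condense with ring A of a second molecule. Fallback that removes the regiochemical question by symmetry; it sets out from 4 and comes back at 7. Friedel–Crafts arylation of 4 with an excess of phloroglucinol (Me3SiOTf, THF/CH2Cl2, –78 to –40 °C), whose three ring carbons are equivalent, should give the 4β-(2,4,6-trihydroxyphenyl) adduct F3. Silylation of its only unhindered hydroxyl, the one para to the flavanyl group (chlorotriisopropylsilane, imidazole, DMF, –20 °C), should give the mono-silyl ether F4, and benzylation of the two remaining hydroxyls (benzyl bromide, K2CO3, acetone) should give 7.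

3. Step 10. Alcoholysis of the electron-rich imidate salt may be sluggish, the salt may collapse to the amide with loss of chloromethane, and the ortho ester may hydrolyse during isolation. Fallback that does without 16 and brings in the gallate by acylation; it sets out from 8 and 11 and comes back at 20. The first stage of step 11 is run unchanged to diol 17; commercial trimethyl orthoformate then replaces 16 and should give the 3-O-formate F5 (the ortho-formate variant of the ring closure). Methanolysis (K2CO3, MeOH/THF) should give the flavan-3-ol F2, which is esterified as in the first fallback to give 20.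

**Further compounds**

F1 | step 11 | 4β-{2,6-bis(benzyloxy)-4-[(R)-[(2R)-oxiran-2-yl][3,4,5-tris(benzyloxy)phenyl]methoxy]phenyl}-hexa-O-benzyl-epigallocatechin | O([C@@H]([C@H]1CO1)c1cc(OCc2ccccc2)c(OCc2ccccc2)c(OCc2ccccc2)c1)c1cc(OCc2ccccc2)c([C@H]2c3c(OCc4ccccc4)cc(OCc4ccccc4)cc3O[C@H](c3cc(OCc4ccccc4)c(OCc4ccccc4)c(OCc4ccccc4)c3)[C@@H]2OCc2ccccc2)c(OCc2ccccc2)c1
F2 | step 11 | undeca-O-benzyl epigallocatechin-(4β→6)-epigallocatechin with free lower 3-OH (2,3-cis lower unit) | O[C@@H]1Cc2c(cc(OCc3ccccc3)c([C@H]3c4c(OCc5ccccc5)cc(OCc5ccccc5)cc4O[C@H](c4cc(OCc5ccccc5)c(OCc5ccccc5)c(OCc5ccccc5)c4)[C@@H]3OCc3ccccc3)c2OCc2ccccc2)O[C@@H]1c1cc(OCc2ccccc2)c(OCc2ccccc2)c(OCc2ccccc2)c1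
F3 | step 5 | 4β-(2,4,6-trihydroxyphenyl)-hexa-O-benzyl-epigallocatechin | Oc1cc(O)c([C@H]2c3c(OCc4ccccc4)cc(OCc4ccccc4)cc3O[C@H](c3cc(OCc4ccccc4)c(OCc4ccccc4)c(OCc4ccccc4)c3)[C@@H]2OCc2ccccc2)c(O)c1
F4 | step 5 | 4β-[2,6-dihydroxy-4-(triisopropylsilyloxy)phenyl]-hexa-O-benzyl-epigallocatechin | CC(C)[Si](Oc1cc(O)c([C@H]2c3c(OCc4ccccc4)cc(OCc4ccccc4)cc3O[C@H](c3cc(OCc4ccccc4)c(OCc4ccccc4)c(OCc4ccccc4)c3)[C@@H]2OCc2ccccc2)c(O)c1)(C(C)C)C(C)C
F5 | step 10 | undeca-O-benzyl epigallocatechin-(4β→6)-epigallocatechin 3'-O-formate | O=CO[C@@H]1Cc2c(cc(OCc3ccccc3)c([C@H]3c4c(OCc5ccccc5)cc(OCc5ccccc5)cc4O[C@H](c4cc(OCc5ccccc5)c(OCc5ccccc5)c(OCc5ccccc5)c4)[C@@H]3OCc3ccccc3)c2OCc2ccccc2)O[C@@H]1c1cc(OCc2ccccc2)c(OCc2ccccc2)c(OCc2ccccc2)c1
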